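## The problem

The target, (1R,3S,4R,5R,6S,7R,8S,10R)-1,10:4,5-diepoxy-3-hydroxy-8-tigloyloxygermacr-11(13)-en-12,6-olide, is a ten-membered carbocycle (C1–C10). An α-methylene-γ-lactone is trans-fused across C6–C7 (C12 to O6, C11=C13), O8 carries a tiglate, C3 a free hydroxyl, and C1–C10 and C4–C5 are trans-epoxides. Eight stereocenters sit on a mobile medium ring, so each has to be set on a rigid precursor or come from a stereospecific step. Only C7 can be bought (carvone); C6 and C8 can be set relative to it on a six-membered ring, and C3 and C4 relative to an angular methyl group. Direct closure of a ten-membered ring is costly, and the trisubstituted C1=C10 unit must be E before it is epoxidized. The α-methylene lactone is a Michael acceptor, the epoxides open transannularly under acid, the 3-hydroxy-4,5-epoxide can undergo Payne rearrangement under base, and the tiglate is base-labile, so these groups must appear late and be unmasked under near-neutral conditions. The enabling feature is that C1=C10 and the oxygen-bearing C5 are 1,6-related across the ring. That is the pattern left by heterolysis of the C5–C10 bond of a decalin with a C5 hydroxyl and a C1 leaving group, and the tertiary O4 next to C5 can later become the epoxide oxygen. C1, C5 and C10 of such a decalin are consumed, so their configuration is free and can be chosen to keep every other substituent equatorial.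

## Retrosynthesis

**38 back to 35.** The O8–acyl and O3–benzyl bonds are cut first. The tiglate goes on 8-ol 36, released from silyl ether 35, and the 3-hydroxyl is freed last from PMB ether 37 with buffered DDQ. The order is set by sensitivity: a free 3-hydroxyl beside the 4,5-epoxide must never meet base, and it would compete in the acylation.

**35 back to 32.** The C1–O and C10–O bonds are cut to the E olefin of 34, and C11=C13 is traced to the α-methyl lactone 32. Compound 34 is a 3,8-dioxygenated parthenolide, so the peracid should attack the exposed face of C1=C10 as it does in that ring system. A saturated lactone is preferred to an early methylene lactone because it survives base and hydride and protects O6 and C12 together.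

**32 back to 29.** The C5–O bond of the epoxide is cut. O4 displaces a C5 mesylate (31) with inversion, and the C5 alcohol 30 comes from ketone 29. This is preferred to epoxidizing a C4=C5 olefin because C4 is then fixed on a chair and C5 by a chelate, not by face selectivity on a flexible ring.

**29 back to 27 (key disconnection).** The C5–C10 bond is re-formed in thought. The cyclodecenone 29 becomes trans-decalin 27 with a 5α-hydroxyl and an equatorial 1β-mesylate, which replaces a ten-membered cyclization by the cleavage of a bond shared by two chairs. The C10 methyl is placed cis to the C7 side chain (natural eudesmane series). In this series O3, O4, O6, C7 and O8 are all equatorial in the trans-decalin; the C10-epimeric series would force all five axial. The forward reaction must give only the E olefin and must not disturb C6.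

**27 back to 22.** The lactone C12–O6 bond is cut to tetraol 26. The C5–O and C6–O bonds are cut to the Δ5 olefin of 24, and C12–O to the isopropenyl group of 22. A syn-dihydroxylation from the face opposite both axial methyls gives the trans ring fusion and the 6α-oxygen in one step. The isopropenyl group is hydroborated first so that it cannot compete for the osmium reagent.

**22 back to 14.** C1–O is cut back to the Δ1-enone of 14 (conjugate borylation gives 1α-ol 16), and C3–O to the C3 ketone (triol 17). The 1α-alcohol is inverted through ketone 20, because hydride anti to the angular methyl gives the equatorial 1β-ol 21. O3 is marked as its PMB ether 19 before that oxidation.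

**14 back to 12.** The C4–O bond is cut to the extended enolate of dienone 13, which is the dehydrogenation product of enone 12. With C2 sp2, the dienone can only enolize through C6, so the electrophile is directed to C4 and the Δ5 olefin needed later is created at the same time.

**12 back to 8 and 9.** The C4=C5 and C10–C1 bonds are cut (Robinson annulation) to diketone 11, and then to ketone 8 and ethyl vinyl ketone 9. C10 is the only center that needs reagent control, because axial attack would put the chain cis to the isopropenyl group.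

**8 back to 1.** Ketone 8 comes from enone 7, a carvone with a silyloxy group at C4. Oxygenating carvone directly at this γ-position is not reliable, so the oxygen is introduced at the easily enolized α′-position of (S)-carvone 1 (giving 3 and 4). The carbonyl is then moved across the ring by epoxidation (5), Wharton transposition (6) and oxidation (7). The transposition turns the (S)-carvone skeleton into the (R)-configured one required at C7.

## Roads not taken

**Alternative 1:** The cut is the O–C6 bond of the lactone, made late on a germacrene acid in which C6 is still a methylene group. In the forward step Pd(OAc)2 (divalent palladium) with 1,2-bis(phenylsulfinyl)ethane and benzoquinone would cleave the allylic C6–H bond, and the C12 carboxylate would attack C6 of the π-allyl intermediate to give A1, 3-chloroacetoxy-1,10-epoxy-8-tigloyloxygermacra-4,11(13)-dien-12,6-olide.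
- Merits: it is economical in oxidation state, it needs no protecting group on O6, and it leaves the lactone to the end.
- Weak points: this C–H lactonization is established for terminal olefins, whereas here the olefin is trisubstituted and internal, with three allylic sites (C3–H, C6–H2 and the C4 methyl). The carboxylate could attack either allyl terminus. Nothing but ring conformation would set C6. The 1,10-epoxide would have to survive the Lewis-acidic metal and the acid by-product.
- Comparison: the step does not make the ten-membered ring, and C4=C5 would still have to be epoxidized face-selectively. It would save the C5 redox steps and the selenium chemistry of the chosen plan; against that, the chosen plan sets C6 on a chair and uses only well-established reaction types.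

**Alternative 2:** The cut is C4–C5, which also closes the ring. CrCl2 (divalent chromium) with LiI would reduce a C4 dichloride to a chloro enolate that adds to a C5 aldehyde, and K2CO3 would then close the epoxide to give A2, 4,5-epoxy-3-oxo-8-tigloyloxygermacra-1(10),11(13)-dien-12,6-olide.
- Merits: ring and epoxide form in one flask, the open-chain precursor is convergent, and the E olefin can be made by acyclic methods.
- Weak points: a ten-membered ring closes against entropy and transannular strain. C4 and C5 would be new stereocenters controlled only by a macrocyclic transition state. The aldehyde is α-oxygenated at C6 and can epimerize or eliminate. The methylene lactone and tiglate would be exposed to a reducing metal and to carbonate. The C3 ketone would still need reduction to the 3S alcohol beside an epoxide.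
- Comparison: it is clearly more convergent and would be shorter. The chosen plan offers instead a ring formed without cyclization and a C4 center fixed before the ring is opened.

**Alternative 3:** The cut is C7–C8. CrCl2 (divalent chromium) would turn a C13 allylic bromide on a butenolide into an allylchromium species that attacks a C8 aldehyde through C7. This closes the ring and reveals the methylene lactone in A3, 8-hydroxy-3-(tert-butyldimethylsilyloxy)germacra-1(10),4,11(13)-trien-12,6-olide.
- Merits: one step builds the ring, C7, C8 and the most sensitive group. Intramolecular metal-mediated allylations of this kind are a recognized entry to ten-membered germacranolides.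
- Weak points: the C7/C8 relationship and its relation to C6 rest on the macrocyclic transition state. Both trisubstituted E olefins must be built in the open chain. Two epoxidations must then be chemo- and face-selective on a triene with a free hydroxyl.
- Comparison: in step count this road is the better one, probably by a wide margin. The chosen plan sets against it the stereospecific E geometry from the fragmentation, C3, C4, C6 and C8 set on a rigid decalin, a C4–C5 epoxide made by substitution, and no high-dilution step.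

Key step: step 20

Remarks on the chemistry:
- For 12–28, eudesmane numbering is used and β means the face of the C10 methyl group.
- C11 is formed as a mixture of epimers in step 17. It is carried unassigned through 23–33 and becomes sp2 in step 24.
- Ketone 8 is drawn as its trans epimer; its C2 epimer converges in step 7.

## Route

Step 1
Reactants: 1 (S)-(+)-carvone
Product: 3 (5R,6R)-6-hydroxy-2-methyl-5-(prop-1-en-2-yl)cyclohex-2-en-1-one, via carvone trimethylsilyl dienol ether 2 (not isolated)
Conditions: LiN(iPr)2, THF, −78 °C; Me3SiCl; then mCPBA, NaHCO3, CH2Cl2, −20 °C; 1 M HCl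
Reagents that add atoms: mCPBA, OOC(=O)c1cccc(Cl)c1; chlorotrimethylsilane, C[Si](C)(C)Cl (retained only in 2)
Why: Rubottom oxidation of the kinetic cross-conjugated dienol ether; the peracid attacks the electron-rich enol ether on the face opposite the adjacent isopropenyl group, giving the trans α′-hydroxy enone.

Step 2
Reactants: 3 (5R,6R)-6-hydroxy-2-methyl-5-(prop-1-en-2-yl)cyclohex-2-en-1-one
Product: 4 (5R,6R)-6-(tert-butyldimethylsilyloxy)-2-methyl-5-(prop-1-en-2-yl)cyclohex-2-en-1-one
Conditions: TBSCl, imidazole, DMF, rt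
Reagents that add atoms: tert-butyldimethylsilyl chloride, CC(C)(C)[Si](C)(C)Cl
Why: Standard silylation of a secondary alcohol; the silyl ether must last until step 26.

Step 3
Reactants: 4 (5R,6R)-6-(tert-butyldimethylsilyloxy)-2-methyl-5-(prop-1-en-2-yl)cyclohex-2-en-1-one
Product: 5 2,3-epoxide of 4 with the epoxide oxygen trans to the isopropenyl group
Conditions: H2O2 (30%), NaOH (cat.), MeOH, 0 °C
Reagents that add atoms: hydrogen peroxide, OO
Why: Weitz–Scheffer nucleophilic epoxidation of the enone, as known for carvone; the epoxide configuration is irrelevant because both new centers are lost by step 5.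

Step 4
Reactants: 5 2,3-epoxide of 4
Product: 6 (4S,5R)-4-(tert-butyldimethylsilyloxy)-2-methyl-5-(prop-1-en-2-yl)cyclohex-2-en-1-ol (hydroxyl cis to the silyloxy group)
Conditions: N2H4·H2O, AcOH (cat.), MeOH, 0 °C → rt
Reagents that add atoms: none
Why: Wharton transposition of an α,β-epoxy ketone (hydrazone, epoxide opening, loss of dinitrogen) moves the oxygen from C1 to C3, so the silyloxy carbon becomes allylic to the new olefin.

Step 5
Reactants: 6 (4S,5R)-4-(tert-butyldimethylsilyloxy)-2-methyl-5-(prop-1-en-2-yl)cyclohex-2-en-1-ol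
Product: 7 (4S,5R)-4-(tert-butyldimethylsilyloxy)-2-methyl-5-(prop-1-en-2-yl)cyclohex-2-en-1-one
Conditions: Dess–Martin periodinane, NaHCO3, CH2Cl2, 0 °C
Reagents that add atoms: none
Why: Dess–Martin oxidation of the allylic alcohol gives the transposed enone, which has the (R)-carvone configuration at C5 and the silyloxy group at the γ-carbon, trans to the isopropenyl group.

Step 6
Reactants: 7 (4S,5R)-4-(tert-butyldimethylsilyloxy)-2-methyl-5-(prop-1-en-2-yl)cyclohex-2-en-1-one
Product: 8 (2R,4S,5R)-4-(tert-butyldimethylsilyloxy)-2-methyl-5-(prop-1-en-2-yl)cyclohexan-1-one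
Conditions: LiBH(sBu)3, THF, −78 °C; aqueous work-up
Reagents that add atoms: none
Why: Conjugate reduction of a β-unsubstituted cyclohexenone by a hindered trialkylborohydride, as known for carvone; the isopropenyl group and silyl ether are untouched.

Step 7
Reactants: 8 (2R,4S,5R)-4-(tert-butyldimethylsilyloxy)-2-methyl-5-(prop-1-en-2-yl)cyclohexan-1-one; 9 ethyl vinyl ketone
Product: 11 (2R,4S,5R)-4-(tert-butyldimethylsilyloxy)-2-methyl-2-(3-oxopentyl)-5-(prop-1-en-2-yl)cyclohexan-1-one, via (R)-1-phenylethylamine ketimine 10 (not isolated)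
Conditions: (R)-PhCH(Me)NH2, TsOH (cat.), PhMe, reflux (−H2O); 9, THF, 40 °C; then 10% aq. AcOH, rt
Reagents that add atoms: (R)-1-phenylethylamine, C[C@@H](N)c1ccccc1 (retained only in 10)
Why: Michael addition of the more substituted secondary enamine tautomer of a chiral imine through an aza-ene-type transition state. The (R)-amine is the one that turns the parent dihydrocarvone into the α-cyperone series, so the chain should enter anti to the isopropenyl group and leave the C10 methyl cis to it.

Step 8
Reactants: 11 (2R,4S,5R)-4-(tert-butyldimethylsilyloxy)-2-methyl-2-(3-oxopentyl)-5-(prop-1-en-2-yl)cyclohexan-1-one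
Product: 12 8α-(tert-butyldimethylsilyloxy)eudesma-4,11-dien-3-one
Conditions: NaOMe, MeOH, 50 °C
Reagents that add atoms: none
Why: Intramolecular aldol condensation completes the Robinson annulation; no stereocenter is formed and the silyloxy group is not β to any enolizable position.

Step 9
Reactants: 12 8α-(tert-butyldimethylsilyloxy)eudesma-4,11-dien-3-one
Product: 13 8α-(tert-butyldimethylsilyloxy)eudesma-1,4,11-trien-3-one
Conditions: DDQ, dioxane, reflux
Reagents that add atoms: none
Why: Quinone dehydrogenation of a Δ4-3-ketone to the cross-conjugated 1,4-dien-3-one, standard for steroid and eudesmane enones; it is placed before any PMB ether is present.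

Step 10
Reactants: 13 8α-(tert-butyldimethylsilyloxy)eudesma-1,4,11-trien-3-one
Product: 14 4α-hydroxy-8α-(tert-butyldimethylsilyloxy)eudesma-1,5,11-trien-3-one
Conditions: KN(SiMe3)2, THF, −78 °C; 3-phenyl-2-(phenylsulfonyl)oxaziridine, −78 °C; aqueous work-up
Reagents that add atoms: 3-phenyl-2-(phenylsulfonyl)oxaziridine, O=S(=O)(N1OC1c1ccccc1)c1ccccc1
Why: Deconjugative α-hydroxylation of an extended enolate with a Davis oxaziridine. The dienone can only be deprotonated at C6, and the enolate reacts at its α-carbon C4, as in the C4 alkylation of such enones. The oxidant approaches anti to the axial C10 methyl, giving the 4α-hydroxyl and the Δ5 olefin.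

Step 11
Reactants: 14 4α-hydroxy-8α-(tert-butyldimethylsilyloxy)eudesma-1,5,11-trien-3-one
Product: 16 1α,4α-dihydroxy-8α-(tert-butyldimethylsilyloxy)eudesma-5,11-dien-3-one, via C1 pinacolboronate 15 (not isolated)
Conditions: B2pin2, CuCl (5 mol %), NaOtBu (10 mol %), Xantphos (5 mol %), MeOH, THF, rt; then NaBO3·4H2O, THF/H2O, 0 °C
Reagents that add atoms: sodium perborate, [Na+].[O-]OB=O; bis(pinacolato)diboron, CC1(C)OB(OC1(C)C)B1OC(C)(C)C(C)(C)O1 (retained only in 15)
Why: Copper-catalysed conjugate borylation of the only conjugated olefin, followed by stereoretentive C–B oxidation. Boron adds to C1 anti to the C10 methyl, so the β-hydroxy ketone has the 1α (axial) hydroxyl.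

Step 12
Reactants: 16 1α,4α-dihydroxy-8α-(tert-butyldimethylsilyloxy)eudesma-5,11-dien-3-one
Product: 17 8α-(tert-butyldimethylsilyloxy)eudesma-5,11-diene-1α,3β,4α-triol
Conditions: Me4NBH(OAc)3, MeCN/AcOH, −30 °C
Reagents that add atoms: none
Why: Evans–Saksena hydroxyl-directed reduction. Both the axial 1α-hydroxyl and the 4α-hydroxyl deliver hydride to the α face of C3, giving the equatorial 3β-alcohol (1,3-anti, 3,4-trans) under acidic conditions that spare the β-hydroxy ketone from retro-aldol cleavage.

Step 13
Reactants: 17 8α-(tert-butyldimethylsilyloxy)eudesma-5,11-diene-1α,3β,4α-triol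
Product: 19 3β-(4-methoxybenzyloxy)-8α-(tert-butyldimethylsilyloxy)eudesma-5,11-diene-1α,4α-diol, via 3,4-O-dibutylstannylene acetal 18 (not isolated)
Conditions: Bu2SnO, PhMe, reflux (−H2O); then PMBCl, CsF, DMF, 40 °C
Reagents that add atoms: 4-methoxybenzyl chloride, COc1ccc(CCl)cc1; dibutyltin oxide, CCCC[Sn](=O)CCCC (retained only in 18)
Why: Stannylene-acetal-mediated regioselective O-alkylation. Only the vicinal 3,4-diol forms the acetal, and within it the secondary O3 is alkylated, leaving the isolated 1α-hydroxyl and the tertiary 4α-hydroxyl free.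

Step 14
Reactants: 19 3β-(4-methoxybenzyloxy)-8α-(tert-butyldimethylsilyloxy)eudesma-5,11-diene-1α,4α-diol
Product: 20 4α-hydroxy-3β-(4-methoxybenzyloxy)-8α-(tert-butyldimethylsilyloxy)eudesma-5,11-dien-1-one
Conditions: Dess–Martin periodinane, NaHCO3, CH2Cl2, 0 °C
Reagents that add atoms: none
Why: Dess–Martin oxidation of the only secondary alcohol; buffered, non-basic conditions avoid β-elimination of the C3 ether.

Step 15
Reactants: 20 4α-hydroxy-3β-(4-methoxybenzyloxy)-8α-(tert-butyldimethylsilyloxy)eudesma-5,11-dien-1-one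
Product: 21 3β-(4-methoxybenzyloxy)-8α-(tert-butyldimethylsilyloxy)eudesma-5,11-diene-1β,4α-diol
Conditions: NaBH4, MeOH, −30 °C
Reagents that add atoms: none
Why: Borohydride reduction of a ketone next to a quaternary center; hydride attacks anti to the axial C10 methyl, as in the C1 ketone of the Wieland–Miescher ketone, giving the equatorial 1β-alcohol cis to that methyl.

Step 16
Reactants: 21 3β-(4-methoxybenzyloxy)-8α-(tert-butyldimethylsilyloxy)eudesma-5,11-diene-1β,4α-diol
Product: 22 4α-hydroxy-3β-(4-methoxybenzyloxy)-8α-(tert-butyldimethylsilyloxy)eudesma-5,11-dien-1β-yl methanesulfonate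
Conditions: MsCl, pyridine, DMAP (cat.), CH2Cl2, 0 °C
Reagents that add atoms: methanesulfonyl chloride, CS(Cl)(=O)=O
Why: Sulfonylation of the secondary alcohol in the presence of an unreactive tertiary one. The equatorial neopentyl mesylate has no antiperiplanar hydrogen and cannot be displaced, so it survives steps 17–19.

Step 17
Reactants: 22 4α-hydroxy-3β-(4-methoxybenzyloxy)-8α-(tert-butyldimethylsilyloxy)eudesma-5,11-dien-1β-yl methanesulfonate
Product: 24 4α,12-dihydroxy-3β-(4-methoxybenzyloxy)-8α-(tert-butyldimethylsilyloxy)eudesm-5-en-1β-yl methanesulfonate (C11 epimers), via C12 9-borabicyclononyl borane 23 (not isolated)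
Conditions: 9-BBN (3 equiv), THF, 0 °C → rt; then NaBO3·4H2O, H2O, rt
Reagents that add atoms: sodium perborate, [Na+].[O-]OB=O; 9-borabicyclo[3.3.1]nonane, B1C2CCCC1CCC2 (retained only in 23)
Why: Anti-Markovnikov hydroboration–oxidation of the 1,1-disubstituted olefin. The trisubstituted Δ5 olefin, flanked by two fully substituted carbons, does not react with the bulky borane, and removing the isopropenyl group clears the way for step 18.

Step 18
Reactants: 24 4α,12-dihydroxy-3β-(4-methoxybenzyloxy)-8α-(tert-butyldimethylsilyloxy)eudesm-5-en-1β-yl methanesulfonate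
Product: 26 4α,5α,6α,12-tetrahydroxy-3β-(4-methoxybenzyloxy)-8α-(tert-butyldimethylsilyloxy)eudesman-1β-yl methanesulfonate, via C5/C6 osmate ester TMEDA adduct 25 (not isolated)
Conditions: OsO4 (1.05 equiv), TMEDA, CH2Cl2, −78 °C → rt; then aq. Na2SO3, THF, 40 °C
Reagents that add atoms: osmium tetroxide, O=[Os](=O)(=O)=O
Why: Amine-accelerated, hydrogen-bond-directed syn-dihydroxylation. The reagent is held by the allylic 4α-hydroxyl and adds to the α face, the only face not blocked by the axial C4 and C10 methyl groups and the C7 side chain. This gives the trans ring fusion (5α-OH) and the equatorial 6α-OH trans to C7.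

Step 19
Reactants: 26 4α,5α,6α,12-tetrahydroxy-3β-(4-methoxybenzyloxy)-8α-(tert-butyldimethylsilyloxy)eudesman-1β-yl methanesulfonate
Product: 27 4α,5α-dihydroxy-1β-(methanesulfonyloxy)-3β-(4-methoxybenzyloxy)-8α-(tert-butyldimethylsilyloxy)eudesman-12,6α-olide (C11 epimers)
Conditions: Cu(MeCN)4OTf (5 mol %), 2,2′-bipyridine, ABNO (cat.), N-methylimidazole, MeCN, air, rt
Reagents that add atoms: none
Why: Copper/nitroxyl aerobic oxidative lactonization of a 1,4-diol. The primary C12 alcohol is oxidized to the aldehyde, the lactol closes on the adjacent equatorial O6 (five-membered, trans-fused) and is oxidized again. The tertiary hydroxyls are inert, and this oxidant does not cleave vicinal diols.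

Step 20
Reactants: 27 4α,5α-dihydroxy-1β-(methanesulfonyloxy)-3β-(4-methoxybenzyloxy)-8α-(tert-butyldimethylsilyloxy)eudesman-12,6α-olide
Product: 29 (1(10)E)-4-hydroxy-5-oxo-3-(4-methoxybenzyloxy)-8-(tert-butyldimethylsilyloxy)germacr-1(10)-en-12,6-olide (C3/C4/C6/C7/C8 as in 27), via potassium C5 alkoxide 28 (not isolated)
Conditions: KOtBu (1.1 equiv), THF, −20 → 0 °C; pH 7 buffer
Reagents that add atoms: none
Why: KOtBu deprotonates the tertiary 5α-hydroxyl to alkoxide 28. Its lone pair forms the C5=O π bond while the C5–C10 σ bond, antiperiplanar to the equatorial C1–O bond in the chair of ring A, breaks and C1=C10 forms with loss of mesylate, all in one concerted step. This is the Wharton variant of the Grob fragmentation, established for trans-fused decalin-1,3-diol monosulfonates, which give (E)-cyclodec-5-enones. No bond between ring atoms is formed: the ten-membered ring is released by scission of the bond shared by the two six-membered rings, so no cyclization mode and no dilution are involved. No stereocenter is created; C1, C5 and C10 are lost and C3, C4, C6, C7 and C8 are untouched. The step needs E geometry, and this is secured by the trans ring fusion (10β-methyl, 5α-oxygen) and the 1β-equatorial mesylate, which hold C2 and C9 antiperiplanar about C1–C10 as the bond breaks. Only the C5 alkoxide has a leaving group antiperiplanar to one of its C–C bonds, so the C4 alkoxide and the lactone are spectators; a cold quench with only a slight excess of base protects the C6–H beside the new ketone.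

Step 21
Reactants: 29 (1(10)E)-4-hydroxy-5-oxo-3-(4-methoxybenzyloxy)-8-(tert-butyldimethylsilyloxy)germacr-1(10)-en-12,6-olide
Product: 30 (1(10)E,5S)-4,5-dihydroxy-3-(4-methoxybenzyloxy)-8-(tert-butyldimethylsilyloxy)germacr-1(10)-en-12,6-olide
Conditions: Zn(BH4)2, Et2O/THF, −40 °C
Reagents that add atoms: none
Why: Chelation-controlled (Cram chelate) reduction of an α-hydroxy ketone. Zinc bridges O4 and the C5 carbonyl, and hydride enters from the side of the C4 methyl group, giving the anti 4,5-diol, which is the C5 epimer needed for inversion in step 23. The lactone is not reduced by this reagent.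

Step 22
Reactants: 30 (1(10)E,5S)-4,5-dihydroxy-3-(4-methoxybenzyloxy)-8-(tert-butyldimethylsilyloxy)germacr-1(10)-en-12,6-olide
Product: 31 C5 methanesulfonate of 30
Conditions: MsCl, Et3N, CH2Cl2, −20 °C
Reagents that add atoms: methanesulfonyl chloride, CS(Cl)(=O)=O
Why: Selective sulfonylation of the secondary C5 hydroxyl; the tertiary C4 hydroxyl is not sulfonylated under these conditions.

Step 23
Reactants: 31 C5 methanesulfonate of 30
Product: 32 (4R,5R)-4,5-epoxy-3-(4-methoxybenzyloxy)-8-(tert-butyldimethylsilyloxy)germacr-1(10)-en-12,6-olide (C11 epimers)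
Conditions: NaH, THF, 0 °C → rt
Reagents that add atoms: none
Why: Intramolecular Williamson closure (3-exo-tet). The C4 alkoxide displaces the C5 mesylate with inversion, so the epoxide oxygen is the O4 set in step 10 and the trans epoxide of the target results; a non-nucleophilic base leaves the lactone closed.

Step 24
Reactants: 32 (4R,5R)-4,5-epoxy-3-(4-methoxybenzyloxy)-8-(tert-butyldimethylsilyloxy)germacr-1(10)-en-12,6-olide
Product: 34 (4R,5R)-4,5-epoxy-3-(4-methoxybenzyloxy)-8-(tert-butyldimethylsilyloxy)germacra-1(10),11(13)-dien-12,6-olide, via C11 phenylselenide 33 (not isolated)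
Conditions: LiN(iPr)2, THF, −78 °C; PhSeBr; then H2O2 (30%), pyridine, CH2Cl2, 0 °C → rt
Reagents that add atoms: benzeneselenenyl bromide, Br[Se]c1ccccc1 (retained only in 33)
Why: α-Selenenylation of the lactone enolate and selenoxide syn-elimination, the standard route from 11,13-dihydrogermacranolides to their α-methylene lactones. In a trans-fused lactone selenium enters trans to H7, so only the methyl hydrogens are syn and the exocyclic olefin forms; both C11 epimers converge.

Step 25
Reactants: 34 (4R,5R)-4,5-epoxy-3-(4-methoxybenzyloxy)-8-(tert-butyldimethylsilyloxy)germacra-1(10),11(13)-dien-12,6-olide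
Product: 35 (1R,4R,5R,10R)-1,10:4,5-diepoxy-3-(4-methoxybenzyloxy)-8-(tert-butyldimethylsilyloxy)germacr-11(13)-en-12,6-olide
Conditions: mCPBA, NaHCO3, CH2Cl2, 0 °C
Reagents that add atoms: mCPBA, OOC(=O)c1cccc(Cl)c1
Why: Prilezhaev epoxidation of the only electron-rich olefin; the methylene lactone is electron-poor. Compound 34 has the parthenolide ring system, whose C1=C10 olefin is attacked on its outer face; that face corresponds to the former C1–O bond and to the side opposite the former C5–C10 bond, and gives the (1R,10R) epoxide.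

Step 26
Reactants: 35 (1R,4R,5R,10R)-1,10:4,5-diepoxy-3-(4-methoxybenzyloxy)-8-(tert-butyldimethylsilyloxy)germacr-11(13)-en-12,6-olide
Product: 36 (1R,4R,5R,10R)-1,10:4,5-diepoxy-8-hydroxy-3-(4-methoxybenzyloxy)germacr-11(13)-en-12,6-olide
Conditions: Bu4NF, AcOH (1:1), THF, 0 °C → rt
Reagents that add atoms: none
Why: Fluoride desilylation buffered with acetic acid, so that no free C8 alkoxide can migrate the lactone from O6 to O8 or add to the methylene lactone.

Step 27
Reactants: 36 (1R,4R,5R,10R)-1,10:4,5-diepoxy-8-hydroxy-3-(4-methoxybenzyloxy)germacr-11(13)-en-12,6-olide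
Product: 37 (1R,4R,5R,10R)-1,10:4,5-diepoxy-3-(4-methoxybenzyloxy)-8-tigloyloxygermacr-11(13)-en-12,6-olide
Conditions: tigloyl chloride, Et3N, DMAP (cat.), CH2Cl2, 0 °C → rt
Reagents that add atoms: tigloyl chloride, O=C(Cl)/C(C)=C/C
Why: DMAP-catalysed acylation of the only free hydroxyl; the E (tiglate) geometry is the stable one and is not at risk.

Step 28
Reactants: 37 (1R,4R,5R,10R)-1,10:4,5-diepoxy-3-(4-methoxybenzyloxy)-8-tigloyloxygermacr-11(13)-en-12,6-olide
Product: 38 (1R,3S,4R,5R,6S,7R,8S,10R)-1,10:4,5-diepoxy-3-hydroxy-8-tigloyloxygermacr-11(13)-en-12,6-olide (CNP0350037.1)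
Conditions: DDQ, CH2Cl2/pH 7 phosphate buffer, 0 °C
Reagents that add atoms: none
Why: Oxidative cleavage of the PMB ether under buffered, near-neutral conditions, which avoids acid-induced transannular epoxide opening and base-induced Payne rearrangement of the 3-hydroxy-4,5-epoxide.

## Compound list

1 | (S)-(+)-carvone | CC1=CC[C@@H](CC1=O)C(C)=C | starting material
2 | carvone trimethylsilyl dienol ether (not isolated) | CC1=CC[C@H](C(C)=C)C=C1O[Si](C)(C)C | intermediate
3 | (5R,6R)-6-hydroxy-2-methyl-5-(prop-1-en-2-yl)cyclohex-2-en-1-one | CC1=CC[C@H](C(C)=C)[C@@H](O)C1=O | intermediate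
4 | (5R,6R)-6-(tert-butyldimethylsilyloxy)-2-methyl-5-(prop-1-en-2-yl)cyclohex-2-en-1-one | CC1=CC[C@H](C(C)=C)[C@@H](O[Si](C)(C)C(C)(C)C)C1=O | intermediate
5 | 2,3-epoxide of 4, epoxide oxygen trans to isopropenyl | C[C@]12O[C@H]1C[C@H](C(C)=C)[C@@H](O[Si](C)(C)C(C)(C)C)C2=O | intermediate
6 | (4S,5R)-4-(tert-butyldimethylsilyloxy)-2-methyl-5-(prop-1-en-2-yl)cyclohex-2-en-1-ol, hydroxyl cis to silyloxy | CC1=C[C@H](O[Si](C)(C)C(C)(C)C)[C@@H](C(C)=C)C[C@@H]1O | intermediate
7 | (4S,5R)-4-(tert-butyldimethylsilyloxy)-2-methyl-5-(prop-1-en-2-yl)cyclohex-2-en-1-one | CC1=C[C@H](O[Si](C)(C)C(C)(C)C)[C@@H](C(C)=C)CC1=O | intermediate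
8 | (2R,4S,5R)-4-(tert-butyldimethylsilyloxy)-2-methyl-5-(prop-1-en-2-yl)cyclohexan-1-one | C[C@@H]1C[C@H](O[Si](C)(C)C(C)(C)C)[C@@H](C(C)=C)CC1=O | intermediate
9 | ethyl vinyl ketone (pent-1-en-3-one) | CCC(=O)C=C | starting material
10 | (R)-1-phenylethylamine ketimine of 8 (not isolated) | C[C@@H]1C[C@H](O[Si](C)(C)C(C)(C)C)[C@@H](C(C)=C)CC1=N[C@H](C)c1ccccc1 | intermediate
11 | (2R,4S,5R)-4-(tert-butyldimethylsilyloxy)-2-methyl-2-(3-oxopentyl)-5-(prop-1-en-2-yl)cyclohexan-1-one | CCC(=O)CC[C@]1(C)C[C@H](O[Si](C)(C)C(C)(C)C)[C@@H](C(C)=C)CC1=O | intermediate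
12 | 8α-(tert-butyldimethylsilyloxy)eudesma-4,11-dien-3-one | C1CC(=O)C(C)=C2C[C@H](C(C)=C)[C@@H](O[Si](C)(C)C(C)(C)C)C[C@@]12C | intermediate
13 | 8α-(tert-butyldimethylsilyloxy)eudesma-1,4,11-trien-3-one | C1=CC(=O)C(C)=C2C[C@H](C(C)=C)[C@@H](O[Si](C)(C)C(C)(C)C)C[C@@]12C | intermediate
14 | 4α-hydroxy-8α-(tert-butyldimethylsilyloxy)eudesma-1,5,11-trien-3-one | C1=CC(=O)[C@@](C)(O)C2=C[C@H](C(C)=C)[C@@H](O[Si](C)(C)C(C)(C)C)C[C@@]12C | intermediate
15 | 1α-pinacolboronate of the C3 ketone (not isolated) | CC1(C)OB(OC1(C)C)[C@H]2CC(=O)[C@@](C)(O)C3=C[C@H](C(C)=C)[C@@H](O[Si](C)(C)C(C)(C)C)C[C@@]23C | intermediate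
16 | 1α,4α-dihydroxy-8α-(tert-butyldimethylsilyloxy)eudesma-5,11-dien-3-one | O[C@H]1CC(=O)[C@@](C)(O)C2=C[C@H](C(C)=C)[C@@H](O[Si](C)(C)C(C)(C)C)C[C@@]12C | intermediate
17 | 8α-(tert-butyldimethylsilyloxy)eudesma-5,11-diene-1α,3β,4α-triol | O[C@H]1C[C@H](O)[C@@](C)(O)C2=C[C@H](C(C)=C)[C@@H](O[Si](C)(C)C(C)(C)C)C[C@@]12C | intermediate
18 | 3,4-O-dibutylstannylene acetal of 17 (not isolated) | O[C@H]1C[C@@H]2O[Sn](CCCC)(CCCC)O[C@@]2(C)C3=C[C@H](C(C)=C)[C@@H](O[Si](C)(C)C(C)(C)C)C[C@@]13C | intermediate
19 | 3β-(4-methoxybenzyloxy)-8α-(tert-butyldimethylsilyloxy)eudesma-5,11-diene-1α,4α-diol | O[C@H]1C[C@H](OCc2ccc(OC)cc2)[C@@](C)(O)C3=C[C@H](C(C)=C)[C@@H](O[Si](C)(C)C(C)(C)C)C[C@@]13C | intermediate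
20 | 4α-hydroxy-3β-(4-methoxybenzyloxy)-8α-(tert-butyldimethylsilyloxy)eudesma-5,11-dien-1-one | O=C1C[C@H](OCc2ccc(OC)cc2)[C@@](C)(O)C3=C[C@H](C(C)=C)[C@@H](O[Si](C)(C)C(C)(C)C)C[C@@]13C | intermediate
21 | 3β-(4-methoxybenzyloxy)-8α-(tert-butyldimethylsilyloxy)eudesma-5,11-diene-1β,4α-diol | O[C@@H]1C[C@H](OCc2ccc(OC)cc2)[C@@](C)(O)C3=C[C@H](C(C)=C)[C@@H](O[Si](C)(C)C(C)(C)C)C[C@@]13C | intermediate
22 | 4α-hydroxy-3β-(4-methoxybenzyloxy)-8α-(tert-butyldimethylsilyloxy)eudesma-5,11-dien-1β-yl methanesulfonate | CS(=O)(=O)O[C@@H]1C[C@H](OCc2ccc(OC)cc2)[C@@](C)(O)C3=C[C@H](C(C)=C)[C@@H](O[Si](C)(C)C(C)(C)C)C[C@@]13C | intermediate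
23 | C12 9-borabicyclononyl borane from 22, C11 epimers (not isolated) | CS(=O)(=O)O[C@@H]1C[C@H](OCc2ccc(OC)cc2)[C@@](C)(O)C3=C[C@H](C(C)CB4C5CCCC4CCC5)[C@@H](O[Si](C)(C)C(C)(C)C)C[C@@]13C | intermediate
24 | 4α,12-dihydroxy-3β-(4-methoxybenzyloxy)-8α-(tert-butyldimethylsilyloxy)eudesm-5-en-1β-yl methanesulfonate, C11 epimers | CS(=O)(=O)O[C@@H]1C[C@H](OCc2ccc(OC)cc2)[C@@](C)(O)C3=C[C@H](C(C)CO)[C@@H](O[Si](C)(C)C(C)(C)C)C[C@@]13C | intermediate
25 | 5α,6α-osmate ester of 24 as its TMEDA adduct (not isolated) | CS(=O)(=O)O[C@@H]1C[C@H](OCc2ccc(OC)cc2)[C@@](C)(O)[C@]34O[Os](=O)(=O)O[C@H]3[C@H](C(C)CO)[C@@H](O[Si](C)(C)C(C)(C)C)C[C@@]14C.CN(C)CCN(C)C | intermediate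
26 | 4α,5α,6α,12-tetrahydroxy-3β-(4-methoxybenzyloxy)-8α-(tert-butyldimethylsilyloxy)eudesman-1β-yl methanesulfonate, C11 epimers | CS(=O)(=O)O[C@@H]1C[C@H](OCc2ccc(OC)cc2)[C@@](C)(O)[C@]3(O)[C@@H](O)[C@H](C(C)CO)[C@@H](O[Si](C)(C)C(C)(C)C)C[C@@]13C | intermediate
27 | 4α,5α-dihydroxy-1β-(methanesulfonyloxy)-3β-(4-methoxybenzyloxy)-8α-(tert-butyldimethylsilyloxy)eudesman-12,6α-olide, C11 epimers (key-step precursor) | CS(=O)(=O)O[C@@H]1C[C@H](OCc4ccc(OC)cc4)[C@@](C)(O)[C@]2(O)[C@H]3OC(=O)C(C)[C@@H]3[C@@H](O[Si](C)(C)C(C)(C)C)C[C@@]12C | intermediate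
28 | potassium C5 alkoxide of 27 (not isolated) | CS(=O)(=O)O[C@@H]1C[C@H](OCc4ccc(OC)cc4)[C@@](C)(O)[C@]2([O-])[C@H]3OC(=O)C(C)[C@@H]3[C@@H](O[Si](C)(C)C(C)(C)C)C[C@@]12C.[K+] | intermediate
29 | (1(10)E)-4-hydroxy-5-oxo-3-(4-methoxybenzyloxy)-8-(tert-butyldimethylsilyloxy)germacr-1(10)-en-12,6-olide, C11 epimers (key-step product) | O=C1[C@H]2OC(=O)C(C)[C@@H]2[C@@H](O[Si](C)(C)C(C)(C)C)C/C(C)=C/C[C@H](OCc2ccc(OC)cc2)[C@@]1(C)O | intermediate
30 | (1(10)E,5S)-4,5-dihydroxy-3-(4-methoxybenzyloxy)-8-(tert-butyldimethylsilyloxy)germacr-1(10)-en-12,6-olide, C11 epimers | O[C@H]1[C@H]2OC(=O)C(C)[C@@H]2[C@@H](O[Si](C)(C)C(C)(C)C)C/C(C)=C/C[C@H](OCc2ccc(OC)cc2)[C@@]1(C)O | intermediate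
31 | C5 methanesulfonate of 30 | CS(=O)(=O)O[C@H]1[C@H]2OC(=O)C(C)[C@@H]2[C@@H](O[Si](C)(C)C(C)(C)C)C/C(C)=C/C[C@H](OCc2ccc(OC)cc2)[C@@]1(C)O | intermediate
32 | (4R,5R)-4,5-epoxy-3-(4-methoxybenzyloxy)-8-(tert-butyldimethylsilyloxy)germacr-1(10)-en-12,6-olide, C11 epimers | CC1C(=O)O[C@H]2[C@H]1[C@@H](O[Si](C)(C)C(C)(C)C)C/C(C)=C/C[C@H](OCc3ccc(OC)cc3)[C@@]1(C)O[C@H]21 | intermediate
33 | C11 phenylselenide of 32, C11 unassigned (not isolated) | CC1([Se]c3ccccc3)C(=O)O[C@H]2[C@H]1[C@@H](O[Si](C)(C)C(C)(C)C)C/C(C)=C/C[C@H](OCc3ccc(OC)cc3)[C@@]1(C)O[C@H]21 | intermediate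
34 | (4R,5R)-4,5-epoxy-3-(4-methoxybenzyloxy)-8-(tert-butyldimethylsilyloxy)germacra-1(10),11(13)-dien-12,6-olide | C=C1C(=O)O[C@H]2[C@H]1[C@@H](O[Si](C)(C)C(C)(C)C)C/C(C)=C/C[C@H](OCc3ccc(OC)cc3)[C@@]1(C)O[C@H]21 | intermediate
35 | (1R,4R,5R,10R)-1,10:4,5-diepoxy-3-(4-methoxybenzyloxy)-8-(tert-butyldimethylsilyloxy)germacr-11(13)-en-12,6-olide | C=C1C(=O)O[C@H]2[C@H]1[C@@H](O[Si](C)(C)C(C)(C)C)C[C@@]1(C)O[C@@H]1C[C@H](OCc3ccc(OC)cc3)[C@@]1(C)O[C@H]21 | intermediate
36 | (1R,4R,5R,10R)-1,10:4,5-diepoxy-8-hydroxy-3-(4-methoxybenzyloxy)germacr-11(13)-en-12,6-olide | C=C1C(=O)O[C@H]2[C@H]1[C@@H](O)C[C@@]1(C)O[C@@H]1C[C@H](OCc3ccc(OC)cc3)[C@@]1(C)O[C@H]21 | intermediate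
37 | (1R,4R,5R,10R)-1,10:4,5-diepoxy-3-(4-methoxybenzyloxy)-8-tigloyloxygermacr-11(13)-en-12,6-olide | C=C1C(=O)O[C@H]2[C@H]1[C@@H](OC(=O)/C(C)=C/C)C[C@@]1(C)O[C@@H]1C[C@H](OCc3ccc(OC)cc3)[C@@]1(C)O[C@H]21 | intermediate
38 | (1R,3S,4R,5R,6S,7R,8S,10R)-1,10:4,5-diepoxy-3-hydroxy-8-tigloyloxygermacr-11(13)-en-12,6-olide (CNP0350037.1) | C=C1C(=O)O[C@H]2[C@H]1[C@@H](OC(=O)/C(C)=C/C)C[C@@]1(C)O[C@@H]1C[C@H](O)[C@@]1(C)O[C@H]21 | target

## Step count and least certain steps

Total: 28 steps. Longest linear sequence: 28 steps from (S)-carvone 1; ethyl vinyl ketone 9 and the reagents are purchased.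

**Step 20 (key step).** The most likely failure is not the fragmentation but what the base does afterwards: enolization of the new ketone toward C6 (epimerization next to the lactone oxygen), α-ketol rearrangement of the free C4-hydroxy ketone, or acyl migration of the lactone to the neighbouring alkoxide. Fallback: starting from 27, the less shielded equatorial C4 hydroxyl is silylated with Et3SiOTf and 2,6-lutidine to give the 4α-triethylsilyl ether of 27 F1. The same fragmentation then gives the 4-triethylsilyloxy cyclodecenone F2, which has no free α-hydroxyl. HF·pyridine in THF/pyridine removes the tertiary triethylsilyl group in the presence of the secondary TBS ether and returns to 29.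

**Step 7.** Poor facial selectivity at C10 is the risk, because the auxiliary has to override the substrate's preference for axial attack cis to the isopropenyl group. Fallback with catalyst control, starting from 7: conjugate reduction with LiBH(sBu)3 and trapping with allyl chloroformate gives the allyl enol carbonate F3. Decarboxylative asymmetric allylic alkylation with Pd2(dba)3 (zerovalent palladium) and (S)-t-Bu-PHOX gives the α-allyl ketone F4. Aldehyde-selective Wacker oxidation (PdCl2(PhCN)2, CuCl2, AgNO2, O2), which leaves the 1,1-disubstituted olefin alone, gives the aldehyde F5. EtMgBr at −78 °C gives the ethyl carbinol F6, and Dess–Martin oxidation returns to 11.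

**Step 10.** The oxidant may attack the extended enolate at C6 instead of C4, or the hindered enolate may react sluggishly. Fallback starting from 13: the same enolate is protonated kinetically at C4 (AcOH, −78 °C) to give the deconjugated 4-H eudesma-1,5,11-trien-3-one F7. Its doubly activated tertiary C4–H is then hydroxylated with SeO2 (cat.) and tBuOOH by an ene reaction and [2,3]-shift on the α face, returning to 14.

**Step 18.** The trisubstituted olefin lies between two fully substituted carbons, and osmylation may simply not proceed. Fallback starting from 24: mCPBA (NaHCO3), directed by the C4 hydroxyl, gives the 5α,6α-epoxide F8. CO2 with LiBr in N-methylpyrrolidone at 80 °C converts it, by bromide opening at C6 and carbonate closure (double inversion at C6), into the cis-5α,6α-cyclic carbonate F9. iBu2AlH at −78 °C cleaves the carbonate without generating a free alkoxide next to the mesylate and returns to 26.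

**Step 21.** The ten-membered ring, and not the zinc chelate, may decide which face of the ketone is open, which would erode or reverse the selectivity at C5. Fallback with reagent control, starting from 29: Me3SiOTf and 2,6-lutidine give the C4 trimethylsilyl ether of 29 F10. Reduction with catecholborane and the enantiomer of the CBS oxazaborolidine that delivers hydride to the face leading to the 5S alcohol gives the silyl ether alcohol F11. Citric acid in methanol removes the silyl group and returns to 30.

**Step 25.** If the ring of 34 adopts a different conformation, the peracid would attack the other face of C1=C10. Fallback starting from 34, delivering oxygen to the opposite face: N-bromosuccinimide in buffered aqueous dimethoxyethane forms the bromonium ion on the exposed face, and water opens it at C10 from the other side to give the 1-bromo-10-hydroxy compound F12. DBU closes the epoxide with inversion at C1 and returns to 35. Transannular participation of the 4,5-epoxide is the risk of this variant.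

## Further compounds

F1 | step 20 | 4α-triethylsilyl ether of 27 | CS(=O)(=O)O[C@@H]1C[C@H](OCc4ccc(OC)cc4)[C@@](C)(O[Si](CC)(CC)CC)[C@]2(O)[C@H]3OC(=O)C(C)[C@@H]3[C@@H](O[Si](C)(C)C(C)(C)C)C[C@@]12C
F2 | step 20 | 4-triethylsilyl ether of 29 | O=C1[C@H]2OC(=O)C(C)[C@@H]2[C@@H](O[Si](C)(C)C(C)(C)C)C/C(C)=C/C[C@H](OCc2ccc(OC)cc2)[C@@]1(C)O[Si](CC)(CC)CC
F3 | step 7 | allyl enol carbonate from 7 | C=CCOC(=O)OC1=C(C)C[C@H](O[Si](C)(C)C(C)(C)C)[C@@H](C(C)=C)C1
F4 | step 7 | 2-allyl-4-(tert-butyldimethylsilyloxy)-2-methyl-5-(prop-1-en-2-yl)cyclohexan-1-one, allyl trans to isopropenyl | C=CC[C@]1(C)C[C@H](O[Si](C)(C)C(C)(C)C)[C@@H](C(C)=C)CC1=O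
F5 | step 7 | 3-[1-methyl-2-oxocyclohexyl]propanal derived from F4 | O=CCC[C@]1(C)C[C@H](O[Si](C)(C)C(C)(C)C)[C@@H](C(C)=C)CC1=O
F6 | step 7 | 2-(3-hydroxypentyl) ketone, carbinol epimers | CCC(O)CC[C@]1(C)C[C@H](O[Si](C)(C)C(C)(C)C)[C@@H](C(C)=C)CC1=O
F7 | step 10 | 8α-(tert-butyldimethylsilyloxy)eudesma-1,5,11-trien-3-one, C4 epimers | C1=CC(=O)C(C)C2=C[C@H](C(C)=C)[C@@H](O[Si](C)(C)C(C)(C)C)C[C@@]12C
F8 | step 18 | 5α,6α-epoxide of 24 | CS(=O)(=O)O[C@@H]1C[C@H](OCc2ccc(OC)cc2)[C@@](C)(O)[C@]34O[C@H]3[C@H](C(C)CO)[C@@H](O[Si](C)(C)C(C)(C)C)C[C@@]14C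
F9 | step 18 | 5α,6α-cyclic carbonate of 26 | CS(=O)(=O)O[C@@H]1C[C@H](OCc2ccc(OC)cc2)[C@@](C)(O)[C@]34OC(=O)O[C@H]3[C@H](C(C)CO)[C@@H](O[Si](C)(C)C(C)(C)C)C[C@@]14C
F10 | step 21 | 4-trimethylsilyl ether of 29 | O=C1[C@H]2OC(=O)C(C)[C@@H]2[C@@H](O[Si](C)(C)C(C)(C)C)C/C(C)=C/C[C@H](OCc2ccc(OC)cc2)[C@@]1(C)O[Si](C)(C)C
F11 | step 21 | 4-trimethylsilyl ether of 30 | O[C@H]1[C@H]2OC(=O)C(C)[C@@H]2[C@@H](O[Si](C)(C)C(C)(C)C)C/C(C)=C/C[C@H](OCc2ccc(OC)cc2)[C@@]1(C)O[Si](C)(C)C
F12 | step 25 | 1-bromo-10-hydroxy derivative of 34 | C=C1C(=O)O[C@H]2[C@H]1[C@@H](O[Si](C)(C)C(C)(C)C)C[C@@](C)(O)[C@@H](Br)C[C@H](OCc3ccc(OC)cc3)[C@@]1(C)O[C@H]21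
A1 | alternative 1 | 3-chloroacetoxy-1,10-epoxy-8-tigloyloxygermacra-4,11(13)-dien-12,6-olide | C=C1C(=O)O[C@H]2[C@H]1[C@@H](OC(=O)/C(C)=C/C)C[C@@]1(C)O[C@@H]1C[C@H](OC(=O)CCl)/C(C)=C/2
A2 | alternative 2 | 4,5-epoxy-3-oxo-8-tigloyloxygermacra-1(10),11(13)-dien-12,6-olide | C=C1C(=O)O[C@H]2[C@H]1[C@@H](OC(=O)/C(C)=C/C)C/C(C)=C/CC(=O)[C@@]1(C)O[C@H]21
A3 | alternative 3 | 8-hydroxy-3-(tert-butyldimethylsilyloxy)germacra-1(10),4,11(13)-trien-12,6-olide | C=C1C(=O)O[C@H]2[C@H]1[C@@H](O)C/C(C)=C/C[C@H](O[Si](C)(C)C(C)(C)C)/C(C)=C/2
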